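**Retrosynthetic overview**
1. C1–C8 (closes ring B, last bond): a C8 tertiary carbocation equivalent is captured by the C1 enol carbon of a C5-dialkylated, dearomatised acylphloroglucinol, as in the presumed biosynthesis, run here as a stereoinvertive displacement of a tertiary sulfate.
2. C5–C6: dearomative C-alkylation of a 3,5-diprenyl acylphloroglucinol by the primary carbon of a chiral 1,3-cyclic sulfate; both bonds are made in one flask (formal 3+3 annulation).
3. Cyclic sulfate (C6–C7–C8 with both side chains): nerol, Sharpless epoxidation, anti opening at C2 by a prenyl copper reagent, sulfation.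
4. Acylphloroglucinol: Houben–Hoesch acylation of phloroglucinol, double C-prenylation, silylation of the lone phenol.
5. Ring order: ring A is the phloroglucinol ring (aromatic, dearomatised at C5 in the key step); ring B is formed last.

Assumption: the enolised β-triketone is written as the tautomer of the given SMILES and all its tautomers count as one compound; core atoms are numbered as in bicyclo[3.3.1]nonane (C1 and C5 bridgeheads, C9 bridging C=O, C7 the CH, C8 the quaternary carbon).

**Step 1**
Reactants: 1 phloroglucinol (benzene-1,3,5-triol); 2 3-hydroxybenzonitrile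
Product: 4 (3-hydroxyphenyl)(2,4,6-trihydroxyphenyl)methanone, via ketiminium chloride 3 (not isolated)
Conditions: ZnCl2, HCl (g), Et2O, 0 °C to rt; then H2O, reflux
Reagents that add atoms: water, SMILES O
Why: Houben–Hoesch acylation, in which the HCl/ZnCl2-activated nitrile attacks the most electron-rich arene once (the ketiminium salt deactivates the ring) and hydrolysis of the precipitated salt gives the diaryl ketone, with no stereocenter formed.

**Step 2**
Reactants: 4 (3-hydroxyphenyl)(2,4,6-trihydroxyphenyl)methanone; 5 prenyl bromide (1-bromo-3-methylbut-2-ene, 2.1 equiv)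
Product: 6 (3-hydroxyphenyl)[2,4,6-trihydroxy-3,5-bis(3-methylbut-2-en-1-yl)phenyl]methanone
Conditions: KOH (10% aq), 0 °C
Reagents that add atoms: none
Why: C-alkylation of the phloroglucinol polyanion in water (C-prenylation of a phenolate) takes the only two ring C–H positions, while water solvation suppresses O-alkylation of this ring and of the isolated 3'-phenoxide and 2.1 equiv of 5 limits over-alkylation, with no stereocenter formed.

**Step 3**
Reactants: 6 (3-hydroxyphenyl)[2,4,6-trihydroxy-3,5-bis(3-methylbut-2-en-1-yl)phenyl]methanone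
Product: 7 [2,4,6-trihydroxy-3,5-bis(3-methylbut-2-en-1-yl)phenyl]{3-[tri(propan-2-yl)silyloxy]phenyl}methanone
Conditions: iPr3SiCl (1.05 equiv), imidazole, DMF, 0 °C
Reagents that add atoms: chlorotri(propan-2-yl)silane, SMILES CC(C)[Si](Cl)(C(C)C)C(C)C
Why: silyl ether formation with a bulky chlorosilane is selective for the only unhindered phenol (each phloroglucinol OH has two ortho substituents and any silyl ether formed there hydrolyses on work-up), and it is needed because a free 3'-phenoxide would be O-alkylated in step 7.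

**Step 4**
Reactants: 8 nerol ((2Z)-3,7-dimethylocta-2,6-dien-1-ol)
Product: 9 [(2S,3R)-3-methyl-3-(4-methylpent-3-en-1-yl)oxiran-2-yl]methanol
Conditions: Ti(OiPr)4 (10 mol%), L-(+)-diethyl tartrate (12 mol%), tBuOOH, 4 Å MS, CH2Cl2, −20 °C
Reagents that add atoms: tert-butyl hydroperoxide, SMILES CC(C)(C)OO
Why: Sharpless asymmetric epoxidation is directed by the allylic alcohol so only the 2,3-alkene reacts, and L-(+)-tartrate delivers oxygen to the face that gives (2S,3R) (about 90–95% ee expected), which fixes the absolute configuration of C8 and, through step 5, of C7.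

**Step 5**
Reactants: 9 [(2S,3R)-3-methyl-3-(4-methylpent-3-en-1-yl)oxiran-2-yl]methanol; 10 (3-methylbut-2-en-1-yl)magnesium chloride (3 equiv)
Product: 11 (2R,3R)-3,7-dimethyl-2-(3-methylbut-2-en-1-yl)oct-6-ene-1,3-diol
Conditions: CuI (15 mol%), THF, −40 to 0 °C; then aq NH4Cl
Reagents that add atoms: none
Why: copper-catalysed Grignard opening of an epoxide (SN2) occurs at C2 because C3 is fully substituted, the allylic copper species couples through its unsubstituted CH2 terminus, and inversion at C2 with C3 untouched gives the anti 1,3-diol in which the future C7 is R.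

**Step 6**
Reactants: 11 (2R,3R)-3,7-dimethyl-2-(3-methylbut-2-en-1-yl)oct-6-ene-1,3-diol
Product: 12 (4R,5R)-4-methyl-4-(4-methylpent-3-en-1-yl)-5-(3-methylbut-2-en-1-yl)-1,3,2-dioxathiane 2,2-dioxide
Conditions: NaH (2.2 equiv), 1,1'-sulfonyldiimidazole (1.2 equiv), THF, −40 to 0 °C
Reagents that add atoms: 1,1'-sulfonyldiimidazole, SMILES O=S(=O)(n1ccnc1)n1ccnc1
Why: cyclic sulfate formation by double O-sulfonylation (the primary alkoxide reacts first, the tertiary alkoxide then closes the six-membered ring at sulfur) needs no oxidant, so both trisubstituted alkenes survive and neither stereocenter is touched.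

**Step 7**
Reactants: 7 [2,4,6-trihydroxy-3,5-bis(3-methylbut-2-en-1-yl)phenyl]{3-[tri(propan-2-yl)silyloxy]phenyl}methanone; 12 (4R,5R)-4-methyl-4-(4-methylpent-3-en-1-yl)-5-(3-methylbut-2-en-1-yl)-1,3,2-dioxathiane 2,2-dioxide
Product: 15 (1S,5S,7R,8S)-4-hydroxy-3-(3-hydroxybenzoyl)-8-methyl-1,5,7-tris(3-methylbut-2-en-1-yl)-8-(4-methylpent-3-en-1-yl)bicyclo[3.3.1]non-3-ene-2,9-dione, via C5-alkylated tertiary sulfate 13 (not isolated), via silyl-protected bicyclic trione 14 (not isolated)
Conditions: (a) LiN(SiMe3)2 (3.0 equiv), THF, −78 °C, then 12, −78 to 23 °C; (b) solvent switch to CH2Cl2, Me3SiOTf (6 equiv), 2,6-lutidine (2 equiv), −78 to −20 °C; (c) Bu4NF, THF, 0 °C, then aq NH4Cl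
Reagents that add atoms: none
Why: Proposed new method: in (a) the trilithium salt of 7 is C-alkylated at a prenyl-bearing ring carbon by SN2 attack on the primary carbon of 12 (closest known: dearomative C-alkylation of acylphloroglucinol polyanions with β-branched primary triflates, and SN2 opening of 1,3-cyclic sulfates by carbanions at the less substituted carbon), which creates C5 without control (about 1:1) and leaves the tertiary C8–O bond as a sulfate monoester; in (b) Me3SiOTf converts the enolates into silyl enol ethers and the sulfate into a neutral silyl sulfate leaving group, whose ionisation is assisted from the rear by the C1 silyl enol ether carbon through a chair transition state with the C7 prenyl equatorial (closest known: Lewis-acid α-tert-alkylation of silyl enol ethers, epoxide-opening cyclisations of enol ethers at a tertiary carbon with inversion, and stereoinvertive SN1 substitution of tertiary esters through contact ion pairs), so that C8 goes from R in 12 to S, C1 follows from the bridged ring, and only the C5 epimer drawn for 13 can reach this chair, the other C5 epimer and any C8 epimer being removed by chromatography (at most about half of the material is productive); in (c) fluoride cleaves the silyl enol ether and the aryl silyl ether in the same flask.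

**Compound list**
1 | phloroglucinol (benzene-1,3,5-triol) | Oc1cc(O)cc(O)c1 | starting material
2 | 3-hydroxybenzonitrile | N#Cc1cccc(O)c1 | starting material
3 | (3-hydroxyphenyl)(2,4,6-trihydroxyphenyl)methaniminium chloride | [NH2+]=C(c1cccc(O)c1)c1c(O)cc(O)cc1O.[Cl-] | intermediate
4 | (3-hydroxyphenyl)(2,4,6-trihydroxyphenyl)methanone | O=C(c1cccc(O)c1)c1c(O)cc(O)cc1O | intermediate
5 | prenyl bromide (1-bromo-3-methylbut-2-ene) | CC(C)=CCBr | starting material
6 | (3-hydroxyphenyl)[2,4,6-trihydroxy-3,5-bis(3-methylbut-2-en-1-yl)phenyl]methanone | CC(C)=CCc1c(O)c(CC=C(C)C)c(O)c(C(=O)c2cccc(O)c2)c1O | intermediate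
7 | [2,4,6-trihydroxy-3,5-bis(3-methylbut-2-en-1-yl)phenyl]{3-[tri(propan-2-yl)silyloxy]phenyl}methanone | CC(C)=CCc1c(O)c(CC=C(C)C)c(O)c(C(=O)c2cccc(O[Si](C(C)C)(C(C)C)C(C)C)c2)c1O | intermediate
8 | nerol ((2Z)-3,7-dimethylocta-2,6-dien-1-ol) | CC(C)=CCC/C(C)=C\CO | starting material
9 | [(2S,3R)-3-methyl-3-(4-methylpent-3-en-1-yl)oxiran-2-yl]methanol | CC(C)=CCC[C@@]1(C)O[C@H]1CO | intermediate
10 | (3-methylbut-2-en-1-yl)magnesium chloride | CC(C)=CC[Mg]Cl | starting material
11 | (2R,3R)-3,7-dimethyl-2-(3-methylbut-2-en-1-yl)oct-6-ene-1,3-diol | CC(C)=CCC[C@](O)(C)[C@H](CC=C(C)C)CO | intermediate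
12 | (4R,5R)-4-methyl-4-(4-methylpent-3-en-1-yl)-5-(3-methylbut-2-en-1-yl)-1,3,2-dioxathiane 2,2-dioxide | CC(C)=CCC[C@@]1(C)OS(=O)(=O)OC[C@H]1CC=C(C)C | intermediate
13 | (6R)-6-[(2R,3R)-3,7-dimethyl-2-(3-methylbut-2-en-1-yl)-3-(sulfooxy)oct-6-en-1-yl]-3,5-dihydroxy-4,6-bis(3-methylbut-2-en-1-yl)-2-{3-[tri(propan-2-yl)silyloxy]benzoyl}cyclohexa-2,4-dien-1-one (lithium salt in the flask, drawn as the free acid) | CC(C)=CCC[C@@](C)(OS(=O)(=O)O)[C@H](CC=C(C)C)C[C@@]1(CC=C(C)C)C(=O)C(C(=O)c2cccc(O[Si](C(C)C)(C(C)C)C(C)C)c2)=C(O)C(CC=C(C)C)=C1O | intermediate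
14 | (1S,5S,7R,8S)-4-hydroxy-8-methyl-1,5,7-tris(3-methylbut-2-en-1-yl)-8-(4-methylpent-3-en-1-yl)-3-{3-[tri(propan-2-yl)silyloxy]benzoyl}bicyclo[3.3.1]non-3-ene-2,9-dione (trimethylsilyl enol ether in the flask, drawn as the free enol) | CC(C)=CCC[C@@]1(C)[C@H](CC=C(C)C)C[C@]2(CC=C(C)C)C(=O)[C@@]1(CC=C(C)C)C(=O)C(C(=O)c1cccc(O[Si](C(C)C)(C(C)C)C(C)C)c1)=C2O | intermediate
15 | (1S,5S,7R,8S)-4-hydroxy-3-(3-hydroxybenzoyl)-8-methyl-1,5,7-tris(3-methylbut-2-en-1-yl)-8-(4-methylpent-3-en-1-yl)bicyclo[3.3.1]non-3-ene-2,9-dione | CC(C)=CCC[C@@]1(C)[C@H](CC=C(C)C)C[C@]2(CC=C(C)C)C(=O)[C@@]1(CC=C(C)C)C(=O)C(C(=O)c1cccc(O)c1)=C2O | target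

**Totals**
Total step count: 7 (isolated products 4, 6, 7, 9, 11, 12 and 15).
Longest linear sequence: 4 steps (1 → 4 → 6 → 7 → 15, or equally 8 → 9 → 11 → 12 → 15).
The enantiomeric purity of 15 equals that of 9, because the later separations remove diastereomers only.

**Three steps most likely to fail**

Step 7 (one-flask annulation). Risks: O-alkylation instead of C-alkylation, elimination of the tertiary sulfate instead of C1–C8 bond formation, partial loss of inversion at C8, and the uncontrolled C5 epimer ratio. Fallback: set out from 11 and 7 and separate the two bond formations. Selective triflation of the primary hydroxyl of 11 (Tf2O, 2,6-lutidine, CH2Cl2, −78 °C) gives (2R,3R)-3-hydroxy-3,7-dimethyl-2-(3-methylbut-2-en-1-yl)oct-6-en-1-yl trifluoromethanesulfonate F1. C-alkylation of the trilithium salt of 7 with F1 (LiN(SiMe3)2, THF, −78 to 0 °C) gives the isolable dearomatised tertiary alcohol (6R)-3,5-dihydroxy-6-[(2R,3R)-3-hydroxy-3,7-dimethyl-2-(3-methylbut-2-en-1-yl)oct-6-en-1-yl]-4,6-bis(3-methylbut-2-en-1-yl)-2-{3-[tri(propan-2-yl)silyloxy]benzoyl}cyclohexa-2,4-dien-1-one F2, whose C5 epimer is separated at this stage. F2 in neat HCO2H at rt ionises to the free C8 cation and closes onto C1 under equilibrating conditions (O-cyclised and formate by-products revert; C8 epimers are separated), which comes back to the route at 14. Bu4NF then gives 15.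

Step 6 (cyclic sulfate with a tertiary C–O bond). Risks: oxetane formation from the intermediate primary imidazole-1-sulfonate, and ionisation of the product on handling. Fallback: set out from 11 and activate it as a tin acetal. Bu2SnO (toluene, reflux, water removal) gives (4R,5R)-2,2-dibutyl-4-methyl-4-(4-methylpent-3-en-1-yl)-5-(3-methylbut-2-en-1-yl)-1,3,2-dioxastanninane F3, and SO2Cl2 (CH2Cl2, −78 °C) converts F3 directly into the cyclic sulfate, coming back to the route at 12. If 12 itself proves too labile to handle, the fallback given for step 7 avoids it.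

Step 5 (prenyl transfer to the epoxide). Risks: coupling through the substituted terminus of the allylic metal (reverse prenyl) and attack at C3. Fallback: set out from 9 and use a symmetrical allyl nucleophile. Allylmagnesium chloride with CuI (THF, −40 to 0 °C) gives (2R,3R)-3,7-dimethyl-2-(prop-2-en-1-yl)oct-6-ene-1,3-diol F4. Cross-metathesis of F4 in neat 2-methylbut-2-ene with the second-generation Grubbs catalyst RuCl2(=CHPh)(PCy3)(H2IMes) converts the allyl into the prenyl group (the existing trisubstituted alkene only exchanges degenerately), coming back to the route at 11.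

**Further compounds**
F1 | step 7 | (2R,3R)-3-hydroxy-3,7-dimethyl-2-(3-methylbut-2-en-1-yl)oct-6-en-1-yl trifluoromethanesulfonate | CC(C)=CCC[C@](O)(C)[C@H](CC=C(C)C)COS(=O)(=O)C(F)(F)F
F2 | step 7 | (6R)-3,5-dihydroxy-6-[(2R,3R)-3-hydroxy-3,7-dimethyl-2-(3-methylbut-2-en-1-yl)oct-6-en-1-yl]-4,6-bis(3-methylbut-2-en-1-yl)-2-{3-[tri(propan-2-yl)silyloxy]benzoyl}cyclohexa-2,4-dien-1-one | CC(C)=CCC[C@](O)(C)[C@H](CC=C(C)C)C[C@@]1(CC=C(C)C)C(=O)C(C(=O)c2cccc(O[Si](C(C)C)(C(C)C)C(C)C)c2)=C(O)C(CC=C(C)C)=C1O
F3 | step 6 | (4R,5R)-2,2-dibutyl-4-methyl-4-(4-methylpent-3-en-1-yl)-5-(3-methylbut-2-en-1-yl)-1,3,2-dioxastanninane | CC(C)=CCC[C@@]1(C)O[Sn](CCCC)(CCCC)OC[C@H]1CC=C(C)C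
F4 | step 5 | (2R,3R)-3,7-dimethyl-2-(prop-2-en-1-yl)oct-6-ene-1,3-diol | CC(C)=CCC[C@](O)(C)[C@H](CC=C)CO
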